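**Plan**
- Retrosynthesis: the two phenol silyl ethers are removed first, then ring A is cut at C4a–C5 and C8a–C8 (with the two-carbon bridge lost as ethylene put back), giving bromoquinone 8 and diene 10.
- Quinone 8 comes from a 1,4-dimethoxyarene; its side chain is cut at C3'=C4' (cross metathesis), at the ester C–O (acylation) and at C1'–C2' (allylation of aldehyde 1).
- Forward: the side chain is assembled on the arene (steps 1–3), the quinone is unmasked (step 4), the diene is made (step 5), ring A arises last (step 6), and the phenols are released (step 7).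
- Enabling feature: ring A (C4a, C5, C6, C7, C8, C8a) carries only two para oxygens, at C5 and C8. It therefore maps onto a symmetric 1,4-dioxygenated cyclohexa-1,3-diene added to a benzoquinone that already holds the full C1' butanoate side chain.
- Stereochemistry: the only stereocentre, C1' (R), is set in step 1 by the (R)-BINOL/Ti(OiPr)4 catalyst and no later step breaks a bond to it.

Key step: step 6

Remark: positions are numbered as in shikonin (quinone ring C1–C4, ring A C5–C8, side chain C1'–C6'). The (R)-BINOL/Ti(OiPr)4 catalyst is assumed to deliver allyl to the Re face of aldehyde 1, as it does with benzaldehyde, which corresponds to (R) at C1'.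

**Step 1**
Reactants: 1 4-bromo-2,5-dimethoxybenzaldehyde; 2 allyltributylstannane
Product: 3 (R)-1-(4-bromo-2,5-dimethoxyphenyl)but-3-en-1-ol
Conditions: (R)-BINOL (10 mol%), Ti(OiPr)4 (10 mol%), 4 Å MS, CH2Cl2, −20 °C; aq. NaHCO3 work-up
Reagents that add atoms: allyltributylstannane (2), C=CC[Sn](CCCC)(CCCC)CCCC
Why: Keck asymmetric allylation, in which the chiral (R)-BINOL/Ti(OiPr)4 Lewis acid activates the aryl aldehyde and directs the allylstannane to its Re face, should set C1' as (R) (OH > aryl > allyl > H) while the aryl bromide and methyl ethers stay inert.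

**Step 2**
Reactants: 3 (R)-1-(4-bromo-2,5-dimethoxyphenyl)but-3-en-1-ol; 4 butanoic anhydride
Product: 5 (R)-1-(4-bromo-2,5-dimethoxyphenyl)but-3-enyl butanoate
Conditions: (PrCO)2O, Et3N, DMAP (cat.), CH2Cl2, 0 °C to rt
Reagents that add atoms: butanoic anhydride (4), CCCC(=O)OC(=O)CCC
Why: DMAP-catalysed acyl transfer to a secondary benzylic alcohol is routine and breaks no bond at C1', so the (R) configuration is retained.

**Step 3**
Reactants: 5 (R)-1-(4-bromo-2,5-dimethoxyphenyl)but-3-enyl butanoate; 6 2-methylbut-2-ene
Product: 7 (R)-1-(4-bromo-2,5-dimethoxyphenyl)-4-methylpent-3-enyl butanoate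
Conditions: (H2IMes)(PCy3)Cl2Ru=CHPh (second-generation Grubbs catalyst, 5 mol%), 2-methylbut-2-ene (excess, cosolvent), CH2Cl2, rt to 35 °C
Reagents that add atoms: 2-methylbut-2-ene (6), CC=C(C)C
Why: Olefin cross metathesis of the terminal alkene with a large excess of 2-methylbut-2-ene should cap the chain with the isopropylidene group and release propene, leaving the ester, the aryl bromide and C1' untouched.

**Step 4**
Reactants: 7 (R)-1-(4-bromo-2,5-dimethoxyphenyl)-4-methylpent-3-enyl butanoate
Product: 8 (R)-1-(4-bromo-3,6-dioxocyclohexa-1,4-dienyl)-4-methylpent-3-enyl butanoate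
Conditions: (NH4)2Ce(NO3)6 (2.5 equiv), MeCN/H2O, 0 °C
Reagents that add atoms: water, O
Why: Oxidative demethylation of a 1,4-dimethoxyarene by tetravalent cerium (arene radical cation, water attack at the methoxy-bearing carbons, loss of two methanol) should give the quinone, because the arene is oxidised much more readily than the trisubstituted alkene and the ester and bromide are inert at 0 °C.

**Step 5**
Reactants: 9 cyclohexane-1,4-dione
Product: 10 1,4-bis(trimethylsilyloxy)cyclohexa-1,3-diene
Conditions: LiN(iPr)2 (commercial solution, 2.2 equiv), Me3SiCl (2.4 equiv), THF, −78 °C to rt; pentane, filtration, distillation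
Reagents that add atoms: chlorotrimethylsilane, C[Si](C)(C)Cl
Why: Double enolate O-silylation with in situ trapping should give the conjugated diene, because the second deprotonation occurs at the CH2 that is both alpha to the remaining ketone and allylic to the first silyl enol ether.

**Step 6**
Reactants: 8 (R)-1-(4-bromo-3,6-dioxocyclohexa-1,4-dienyl)-4-methylpent-3-enyl butanoate; 10 1,4-bis(trimethylsilyloxy)cyclohexa-1,3-diene
Product: 13 butylshikonin 5,8-bis(trimethylsilyl) ether, via bromo Diels–Alder adduct 11 (not isolated), via ethano-bridged quinone 12 (not isolated)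
Conditions: 10 (1.5 equiv), PhMe, 0 °C to rt; then Et3N (1.1 equiv), 0 °C, filtration under argon; then 110 °C; concentration, crude 13 taken on
Reagents that add atoms: none
Why: The electron-rich cyclic diene 10 adds across the bromine-bearing C=C of quinone 8 in a concerted, suprafacial normal-demand Diels–Alder reaction that forms C4a–C5 and C8a–C8 and gives bicyclo[2.2.2]octene 11; Et3N then removes H8a while bromide leaves C4a (E1cB dehydrobromination) to restore the quinone in 12, and heating expels the C9–C10 ethano bridge as ethylene in a retro-[4+2] (Alder–Rickert) cycloreversion driven by aromatisation of ring A. The closest known reaction type is the cycloaddition of 2-bromo-5-alkylbenzoquinones with 1-oxygenated cyclohexa-1,3-dienes followed by HBr loss and thermal ethylene extrusion, as used for juglone-type naphthoquinones. Ring A is closed as a six-membered carbocycle by intermolecular [4+2] cycloaddition, both ring bonds being made in the same step so that no endo or exo cyclisation mode applies, and it becomes aromatic once the two-carbon bridge has left. No stereocentre of the product is made here: the centres created at C4a, C5, C8 and C8a in 11 are all erased on the way to 13, and C1' lies outside the reacting system and keeps its (R) configuration. The selectivity required is site selectivity between the two quinone double bonds, which bromine secures by lowering the LUMO at its own alkene while the branched side chain hinders the other one; because the halogen then departs as bromide, the quinone oxidation level is regained without an oxidant. Regiochemistry is not an issue, since diene 10 is symmetric and both orientations lead to the same ring A.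

**Step 7**
Reactants: 13 butylshikonin 5,8-bis(trimethylsilyl) ether
Product: 14 butylshikonin
Conditions: 0.1 M aq. HCl, THF, 0 °C
Reagents that add atoms: none
Why: Acid-catalysed hydrolysis of the two aryl trimethylsilyl ethers should release the peri phenols, which chelate to the quinone carbonyls, under conditions too mild to affect the secondary butanoate, the alkene or C1'.

**Compound list**
1 | 4-bromo-2,5-dimethoxybenzaldehyde | COc1cc(Br)c(OC)cc1C=O | starting material
2 | allyltributylstannane | C=CC[Sn](CCCC)(CCCC)CCCC | starting material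
3 | (R)-1-(4-bromo-2,5-dimethoxyphenyl)but-3-en-1-ol | O[C@H](CC=C)c1cc(OC)c(Br)cc1OC | intermediate
4 | butanoic anhydride | CCCC(=O)OC(=O)CCC | starting material
5 | (R)-1-(4-bromo-2,5-dimethoxyphenyl)but-3-enyl butanoate | CCCC(=O)O[C@H](CC=C)c1cc(OC)c(Br)cc1OC | intermediate
6 | 2-methylbut-2-ene | CC=C(C)C | starting material
7 | (R)-1-(4-bromo-2,5-dimethoxyphenyl)-4-methylpent-3-enyl butanoate | CCCC(=O)O[C@H](CC=C(C)C)c1cc(OC)c(Br)cc1OC | intermediate
8 | (R)-1-(4-bromo-3,6-dioxocyclohexa-1,4-dienyl)-4-methylpent-3-enyl butanoate | CCCC(=O)O[C@H](CC=C(C)C)C1=CC(=O)C(Br)=CC1=O | intermediate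
9 | cyclohexane-1,4-dione | O=C1CCC(=O)CC1 | starting material
10 | 1,4-bis(trimethylsilyloxy)cyclohexa-1,3-diene | C[Si](C)(C)OC1=CC=C(O[Si](C)(C)C)CC1 | intermediate
11 | (R)-1-[4a-bromo-1,4-dioxo-5,8-bis(trimethylsilyloxy)-1,4,4a,5,8,8a-hexahydro-5,8-ethanonaphthalen-2-yl]-4-methylpent-3-enyl butanoate (cis ring fusion, diastereomer mixture at the transient ring centres) | CCCC(=O)O[C@H](CC=C(C)C)C1=CC(=O)C2(Br)C(C1=O)C3(O[Si](C)(C)C)C=CC2(O[Si](C)(C)C)CC3 | intermediate (not isolated)
12 | (R)-1-[1,4-dioxo-5,8-bis(trimethylsilyloxy)-1,4,5,8-tetrahydro-5,8-ethanonaphthalen-2-yl]-4-methylpent-3-enyl butanoate (diastereomer mixture at the bridgeheads) | CCCC(=O)O[C@H](CC=C(C)C)C1=CC(=O)C2=C(C1=O)C3(O[Si](C)(C)C)C=CC2(O[Si](C)(C)C)CC3 | intermediate (not isolated)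
13 | butylshikonin 5,8-bis(trimethylsilyl) ether, (R)-1-[1,4-dioxo-5,8-bis(trimethylsilyloxy)-1,4-dihydronaphthalen-2-yl]-4-methylpent-3-enyl butanoate | CCCC(=O)O[C@H](CC=C(C)C)C1=CC(=O)c2c(O[Si](C)(C)C)ccc(O[Si](C)(C)C)c2C1=O | intermediate
14 | butylshikonin, (R)-1-(5,8-dihydroxy-1,4-dioxo-1,4-dihydronaphthalen-2-yl)-4-methylpent-3-enyl butanoate | CCCC(=O)O[C@H](CC=C(C)C)C1=CC(=O)c2c(O)ccc(O)c2C1=O | target

**Step count**
Total steps: 7. Longest linear sequence: 6 (steps 1, 2, 3, 4, 6, 7); step 5 is the one-step side branch to the diene.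

**Steps most likely to fail**

1. Step 6. Three processes could go wrong. Butanoic acid could be lost from C1' (elimination toward C2' or ionisation next to the quinone) at the temperature that ethylene extrusion needs. The quinone ester could degrade under base during dehydrobromination. The bridgehead silyl ethers of 11 could cleave early, followed by retro-aldol ring opening.
Fallback: the side-chain oxygen is carried as a silyl ether through ring construction and the butanoyl group is added last. Setting out from 3, silylation (tBuMe2SiCl, imidazole, DMF) should give (R)-[1-(4-bromo-2,5-dimethoxyphenyl)but-3-enyloxy](tert-butyl)dimethylsilane F1. Cross metathesis with 6 under (H2IMes)(PCy3)Cl2Ru=CHPh should give (R)-[1-(4-bromo-2,5-dimethoxyphenyl)-4-methylpent-3-enyloxy](tert-butyl)dimethylsilane F2. Oxidation with (NH4)2Ce(NO3)6 in MeCN/H2O at 0 °C should give the silyl-protected bromoquinone (R)-2-bromo-5-[1-(tert-butyldimethylsilyloxy)-4-methylpent-3-enyl]cyclohexa-2,5-diene-1,4-dione F3. Cycloaddition with 10, Et3N treatment and heating should then pass through the silyl-protected bromo Diels–Alder adduct F4 and the silyl-protected ethano-bridged quinone F5 to shikonin tris(silyl) ether F6, whose side-chain silyl ether should tolerate heating better than the ester. Global desilylation (HF·pyridine, THF, 0 °C) should give (R)-shikonin F7. Carbodiimide esterification (butanoic acid, DCC, DMAP, CH2Cl2, 0 °C) should acylate only the side-chain hydroxyl, because the peri phenols are tied up in hydrogen bonds to the quinone carbonyls. The route is rejoined at 14.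

2. Step 4. Tetravalent cerium could attack the trisubstituted alkene or its allylic positions in competition with oxidation of the bromine-deactivated arene.
Fallback: the quinone is unmasked before the electron-rich alkene exists. Setting out from 5, oxidation with (NH4)2Ce(NO3)6 in MeCN/H2O at 0 °C should give (R)-1-(4-bromo-3,6-dioxocyclohexa-1,4-dienyl)but-3-enyl butanoate F8, whose terminal alkene is much harder to oxidise. Cross metathesis of F8 with 6 under (H2IMes)(PCy3)Cl2Ru=CHPh (quinones are tolerated by this catalyst) should then give 8, where the route is rejoined.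

3. Step 1. Enantiofacial discrimination could be poor, or turnover slow, if the ortho methoxy group chelates the titanium centre and disturbs the catalyst–aldehyde complex.
Fallback: resolution replaces asymmetric induction. Setting out from 1, addition of CH2=CHCH2MgBr (THF, −78 °C) should give racemic 1-(4-bromo-2,5-dimethoxyphenyl)but-3-en-1-ol F9. Lipase-catalysed transesterification (Burkholderia cepacia lipase, vinyl butanoate, tBuOMe, 35 °C) should acylate the (R)-enantiomer preferentially (aryl as the large group, allyl as the medium group) and so give butanoate 5 directly. The slower-reacting (S)-1-(4-bromo-2,5-dimethoxyphenyl)but-3-en-1-ol F10 stays as the alcohol and is removed by chromatography. The route is rejoined at 5.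

**Further compounds**
F1 | step 6 | (R)-[1-(4-bromo-2,5-dimethoxyphenyl)but-3-enyloxy](tert-butyl)dimethylsilane | CC(C)(C)[Si](C)(C)O[C@H](CC=C)c1cc(OC)c(Br)cc1OC
F2 | step 6 | (R)-[1-(4-bromo-2,5-dimethoxyphenyl)-4-methylpent-3-enyloxy](tert-butyl)dimethylsilane | CC(C)(C)[Si](C)(C)O[C@H](CC=C(C)C)c1cc(OC)c(Br)cc1OC
F3 | step 6 | (R)-2-bromo-5-[1-(tert-butyldimethylsilyloxy)-4-methylpent-3-enyl]cyclohexa-2,5-diene-1,4-dione | CC(C)(C)[Si](C)(C)O[C@H](CC=C(C)C)C1=CC(=O)C(Br)=CC1=O
F4 | step 6 | silyl-protected bromo Diels–Alder adduct, 4a-bromo-2-[(R)-1-(tert-butyldimethylsilyloxy)-4-methylpent-3-enyl]-5,8-bis(trimethylsilyloxy)-4a,5,8,8a-tetrahydro-5,8-ethanonaphthalene-1,4-dione | CC(C)(C)[Si](C)(C)O[C@H](CC=C(C)C)C1=CC(=O)C2(Br)C(C1=O)C3(O[Si](C)(C)C)C=CC2(O[Si](C)(C)C)CC3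
F5 | step 6 | silyl-protected ethano-bridged quinone, 2-[(R)-1-(tert-butyldimethylsilyloxy)-4-methylpent-3-enyl]-5,8-bis(trimethylsilyloxy)-5,8-dihydro-5,8-ethanonaphthalene-1,4-dione | CC(C)(C)[Si](C)(C)O[C@H](CC=C(C)C)C1=CC(=O)C2=C(C1=O)C3(O[Si](C)(C)C)C=CC2(O[Si](C)(C)C)CC3
F6 | step 6 | shikonin tris(silyl) ether, 2-[(R)-1-(tert-butyldimethylsilyloxy)-4-methylpent-3-enyl]-5,8-bis(trimethylsilyloxy)naphthalene-1,4-dione | CC(C)(C)[Si](C)(C)O[C@H](CC=C(C)C)C1=CC(=O)c2c(O[Si](C)(C)C)ccc(O[Si](C)(C)C)c2C1=O
F7 | step 6 | (R)-shikonin, 5,8-dihydroxy-2-[(R)-1-hydroxy-4-methylpent-3-enyl]naphthalene-1,4-dione | O[C@H](CC=C(C)C)C1=CC(=O)c2c(O)ccc(O)c2C1=O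
F8 | step 4 | (R)-1-(4-bromo-3,6-dioxocyclohexa-1,4-dienyl)but-3-enyl butanoate | CCCC(=O)O[C@H](CC=C)C1=CC(=O)C(Br)=CC1=O
F9 | step 1 | racemic 1-(4-bromo-2,5-dimethoxyphenyl)but-3-en-1-ol | OC(CC=C)c1cc(OC)c(Br)cc1OC
F10 | step 1 | (S)-1-(4-bromo-2,5-dimethoxyphenyl)but-3-en-1-ol | O[C@@H](CC=C)c1cc(OC)c(Br)cc1OC
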